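**Retrosynthetic overview**

Ring locants follow the target name: C1 (OAc), C2, C3 (=CH), C4 (CMe2), C5 (CHBr), C6 (CH2); side chain C1' (CHBr), C2' (CH2Cl).
The only ring is a cyclohexene whose single C=C (C2=C3) lies between C1 and C4, opposite the unbranched C5–C6 edge. This Diels–Alder retron is cut at C1–C6 and C4–C5 into a 1-acyloxy-2-alkyl-4-methylpenta-1,3-diene (eight of the ten carbons) and methyl vinyl ketone, whose acetyl group stands in for bromine (acetyl → acetate → alcohol → bromide).
The ring is formed in the cycloaddition, which sets C1 and C5 cis but in the mirror-image sense. Each is then inverted once: bromide enters C5 by SN2 on the equatorial oxygen, and acetate enters C1 by a Mitsunobu reaction.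
C2', C1', C2 and C1, with the C1' stereocentre, come from ethyl (3R)-4-chloro-3-hydroxybutanoate (chiral pool); 2-methylpropanal supplies C3, C4 and both methyl groups; the C1' oxygen becomes bromine with inversion in the last step.

Key step: step 5

Remark: the sense of induction of the (S)-oxazaborolidinium salt with this enone is assumed from the usual model for α,β-unsaturated ketones; if it is the opposite, the (R)-catalyst is used and nothing else changes.

**Route**

Step 1
Reactants: 1 ethyl (3R)-4-chloro-3-hydroxybutanoate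
Product: 2 ethyl (3R)-3-{[tert-butyl(dimethyl)silyl]oxy}-4-chlorobutanoate
Conditions: TBSCl, imidazole, DMF, 25 °C
Reagents that add atoms: tert-butyl(chloro)dimethylsilane (TBSCl), CC(C)(C)[Si](C)(C)Cl
Why: Silylation of a secondary alcohol (silyl ether protection) that leaves the stereocentre untouched.

Step 2
Reactants: 2 ethyl (3R)-3-{[tert-butyl(dimethyl)silyl]oxy}-4-chlorobutanoate
Product: 3 (3R)-3-{[tert-butyl(dimethyl)silyl]oxy}-4-chlorobutanal
Conditions: iBu2AlH (1.05 equiv), CH2Cl2, −78 °C; aq. KNaC4H4O6 work-up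
Reagents that add atoms: none
Why: Partial reduction of an ester to the aldehyde, the tetrahedral aluminium hemiacetal being stable at low temperature.

Step 3
Reactants: 3 (3R)-3-{[tert-butyl(dimethyl)silyl]oxy}-4-chlorobutanal; 4 2-methylpropanal
Product: 7 (2E)-2-[(1R)-1-{[tert-butyl(dimethyl)silyl]oxy}-2-chloroethyl]-4-methylpent-2-enal, via tert-butyl imine 5 (not isolated), via hydroxy imine 6 (not isolated)
Conditions: tBuNH2, MgSO4, CH2Cl2, 0 °C; LiN(iPr)2, THF, −78 °C, then 4, −78 °C; aq. oxalic acid, THF, 25 °C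
Reagents that add atoms: none
Why: Wittig directed aldol condensation, in which the lithiated imine adds to the α-branched aldehyde and acid hydrolysis with loss of water should give the more stable (E)-enal; the low temperature should keep the aza-enolate from expelling silyloxide or chloride, and no stereocentre is formed or touched.

Step 4
Reactants: 7 (2E)-2-[(1R)-1-{[tert-butyl(dimethyl)silyl]oxy}-2-chloroethyl]-4-methylpent-2-enal
Product: 9 (1Z)-2-[(1R)-1-{[tert-butyl(dimethyl)silyl]oxy}-2-chloroethyl]-4-methylpenta-1,3-dien-1-yl 2,2-dimethylpropanoate, via potassium dienolate 8 (not isolated)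
Conditions: KN(SiMe3)2, THF, −78 °C; then pivaloyl chloride, −78 → 0 °C
Reagents that add atoms: pivaloyl chloride, CC(C)(C)C(=O)Cl
Why: Dienol ester formation by γ-deprotonation of the enal and O-acylation of the extended enolate; the s-trans enal should place the oxygen trans to the new 2-methylprop-1-enyl group, which is the geometry the cycloaddition needs.

Step 5
Reactants: 9 (1Z)-2-[(1R)-1-{[tert-butyl(dimethyl)silyl]oxy}-2-chloroethyl]-4-methylpenta-1,3-dien-1-yl 2,2-dimethylpropanoate; 10 but-3-en-2-one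
Product: 11 (1S,5R)-5-acetyl-2-[(1R)-1-{[tert-butyl(dimethyl)silyl]oxy}-2-chloroethyl]-4,4-dimethylcyclohex-2-en-1-yl 2,2-dimethylpropanoate
Conditions: (S)-1-(2-methylphenyl)-3,3-diphenyltetrahydro-1H,3H-pyrrolo[1,2-c][1,3,2]oxazaborole (20 mol %), HN(SO2CF3)2 (18 mol %), CH2Cl2, −78 → −20 °C
Reagents that add atoms: none
Why: The N-protonated oxazaborolidine binds the carbonyl oxygen of 10 and the activated enone adds to the s-cis form of 9 in one asynchronous concerted [4+2] cycloaddition (Diels–Alder reaction), the closest precedent being oxazaborolidinium-catalysed additions of acyclic enones and acrylates to oxygenated acyclic dienes. The only ring is closed by this intermolecular cycloaddition, suprafacial on both partners, through a boat-like endo transition state that makes the C1–C6 and C4–C5 bonds together. C1 and C5 should come out cis because the acetyl group is endo and the pivaloyloxy group is on the outside of its diene terminus, and their absolute sense is set by the catalyst, which screens one face of the bound enone and should override the small bias of the remote C1' centre. The step needs the acetyl-bearing carbon to bond to the dimethylated terminus: the CH2 end of the enone should bond first to the unhindered CH(OPiv) terminus because the positive charge that builds up then sits on the fully alkylated allyl unit C2–C3–C4, the acyloxy group being only a weak donor and the substituent on the inner diene carbon adding its usual para preference. The same inner substituent clashes with the inside methyl group in the s-trans rotamer, so the reactive s-cis rotamer should be populated in spite of that methyl group.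

Step 6
Reactants: 11 (1S,5R)-5-acetyl-2-[(1R)-1-{[tert-butyl(dimethyl)silyl]oxy}-2-chloroethyl]-4,4-dimethylcyclohex-2-en-1-yl 2,2-dimethylpropanoate
Product: 12 (1S,5R)-5-(acetyloxy)-2-[(1R)-1-{[tert-butyl(dimethyl)silyl]oxy}-2-chloroethyl]-4,4-dimethylcyclohex-2-en-1-yl 2,2-dimethylpropanoate
Conditions: mCPBA, Na2HPO4, CH2Cl2, 0 → 25 °C
Reagents that add atoms: 3-chloroperoxybenzoic acid (mCPBA), OOC(=O)c1cccc(Cl)c1
Why: Baeyer–Villiger oxidation in which the secondary ring carbon migrates in preference to methyl and with retention, so C5 keeps its configuration; the ring alkene is flanked by the quaternary carbon and two allylic C–O bonds, which should retard epoxidation.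

Step 7
Reactants: 12 (1S,5R)-5-(acetyloxy)-2-[(1R)-1-{[tert-butyl(dimethyl)silyl]oxy}-2-chloroethyl]-4,4-dimethylcyclohex-2-en-1-yl 2,2-dimethylpropanoate
Product: 13 (1S,5R)-2-[(1R)-1-{[tert-butyl(dimethyl)silyl]oxy}-2-chloroethyl]-5-hydroxy-4,4-dimethylcyclohex-2-en-1-yl 2,2-dimethylpropanoate
Conditions: K2CO3 (0.2 equiv), MeOH, 0 °C
Reagents that add atoms: none
Why: Carbonate-catalysed transesterification should remove the acetate while the pivalate (hindered acyl group) and the silyl ether stay.

Step 8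
Reactants: 13 (1S,5R)-2-[(1R)-1-{[tert-butyl(dimethyl)silyl]oxy}-2-chloroethyl]-5-hydroxy-4,4-dimethylcyclohex-2-en-1-yl 2,2-dimethylpropanoate
Product: 14 (1S,5S)-5-bromo-2-[(1R)-1-{[tert-butyl(dimethyl)silyl]oxy}-2-chloroethyl]-4,4-dimethylcyclohex-2-en-1-yl 2,2-dimethylpropanoate
Conditions: CBr4, PPh3, toluene, 25 → 60 °C
Reagents that add atoms: carbon tetrabromide, BrC(Br)(Br)Br
Why: Appel bromination with inversion (SN2 on the alkoxyphosphonium ion), for which the equatorial leaving group at C5 has no antiperiplanar hydrogen for elimination and bromide can enter axially past only the pseudoaxial hydrogen of C1 because the cis pivalate is pseudoequatorial, as known for 3-hydroxy-2,2-dimethylcyclohexane derivatives; C5 becomes S.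

Step 9
Reactants: 14 (1S,5S)-5-bromo-2-[(1R)-1-{[tert-butyl(dimethyl)silyl]oxy}-2-chloroethyl]-4,4-dimethylcyclohex-2-en-1-yl 2,2-dimethylpropanoate
Product: 15 (1S,5S)-5-bromo-2-[(1R)-1-{[tert-butyl(dimethyl)silyl]oxy}-2-chloroethyl]-4,4-dimethylcyclohex-2-en-1-ol
Conditions: iBu2AlH (2.2 equiv), CH2Cl2, −78 °C; aq. KNaC4H4O6 work-up
Reagents that add atoms: none
Why: Reductive cleavage of the pivalate ester at low temperature, which should leave the alkyl halides and the silyl ether alone.

Step 10
Reactants: 15 (1S,5S)-5-bromo-2-[(1R)-1-{[tert-butyl(dimethyl)silyl]oxy}-2-chloroethyl]-4,4-dimethylcyclohex-2-en-1-ol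
Product: 16 (1R,5S)-5-bromo-2-[(1R)-1-{[tert-butyl(dimethyl)silyl]oxy}-2-chloroethyl]-4,4-dimethylcyclohex-2-en-1-yl acetate
Conditions: AcOH, PPh3, diisopropyl azodicarboxylate, toluene, 0 → 25 °C
Reagents that add atoms: acetic acid, CC(=O)O
Why: Mitsunobu reaction in which acetate displaces the activated allylic oxygen with inversion at C1 (the SN2' position is neopentylic), turning the trans bromo alcohol into the cis bromo acetate with 1R.

Step 11
Reactants: 16 (1R,5S)-5-bromo-2-[(1R)-1-{[tert-butyl(dimethyl)silyl]oxy}-2-chloroethyl]-4,4-dimethylcyclohex-2-en-1-yl acetate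
Product: 17 (1R,5S)-5-bromo-2-[(1S)-1-bromo-2-chloroethyl]-4,4-dimethylcyclohex-2-en-1-yl acetate
Conditions: Ph3PBr2, CH2Cl2, 0 → 25 °C
Reagents that add atoms: dibromo(triphenyl)phosphorane (Ph3PBr2), BrP(Br)(c1ccccc1)(c1ccccc1)c1ccccc1
Why: Direct conversion of a silyl ether into a bromide (silyl transfer to bromide, then SN2 on the alkoxyphosphonium ion) should invert C1' to S, attack at the ring CH= carbon being blocked by the adjacent quaternary carbon.

**Compound list**

1 | ethyl (3R)-4-chloro-3-hydroxybutanoate | CCOC(=O)C[C@@H](O)CCl | starting material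
2 | ethyl (3R)-3-{[tert-butyl(dimethyl)silyl]oxy}-4-chlorobutanoate | CCOC(=O)C[C@@H](O[Si](C)(C)C(C)(C)C)CCl | intermediate
3 | (3R)-3-{[tert-butyl(dimethyl)silyl]oxy}-4-chlorobutanal | O=CC[C@@H](O[Si](C)(C)C(C)(C)C)CCl | intermediate
4 | 2-methylpropanal | CC(C)C=O | starting material
5 | (3R)-N-tert-butyl-3-{[tert-butyl(dimethyl)silyl]oxy}-4-chlorobutan-1-imine | CC(C)(C)N=CC[C@@H](O[Si](C)(C)C(C)(C)C)CCl | intermediate
6 | (2R)-3-[(tert-butylimino)methyl]-2-{[tert-butyl(dimethyl)silyl]oxy}-1-chloro-5-methylhexan-4-ol (mixture at C3 and C4) | CC(C)C(O)C(C=NC(C)(C)C)[C@@H](O[Si](C)(C)C(C)(C)C)CCl | intermediate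
7 | (2E)-2-[(1R)-1-{[tert-butyl(dimethyl)silyl]oxy}-2-chloroethyl]-4-methylpent-2-enal | O=C/C(=C/C(C)C)[C@@H](O[Si](C)(C)C(C)(C)C)CCl | intermediate
8 | potassium (1Z)-2-[(1R)-1-{[tert-butyl(dimethyl)silyl]oxy}-2-chloroethyl]-4-methylpenta-1,3-dien-1-olate | [K+].[O-]/C=C(/C=C(C)C)[C@@H](O[Si](C)(C)C(C)(C)C)CCl | intermediate
9 | (1Z)-2-[(1R)-1-{[tert-butyl(dimethyl)silyl]oxy}-2-chloroethyl]-4-methylpenta-1,3-dien-1-yl 2,2-dimethylpropanoate | CC(C)(C)C(=O)O/C=C(/C=C(C)C)[C@@H](O[Si](C)(C)C(C)(C)C)CCl | intermediate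
10 | but-3-en-2-one | CC(=O)C=C | starting material
11 | (1S,5R)-5-acetyl-2-[(1R)-1-{[tert-butyl(dimethyl)silyl]oxy}-2-chloroethyl]-4,4-dimethylcyclohex-2-en-1-yl 2,2-dimethylpropanoate | CC(C)(C)C(=O)O[C@H]1C[C@@H](C(C)=O)C(C)(C)C=C1[C@@H](O[Si](C)(C)C(C)(C)C)CCl | intermediate
12 | (1S,5R)-5-(acetyloxy)-2-[(1R)-1-{[tert-butyl(dimethyl)silyl]oxy}-2-chloroethyl]-4,4-dimethylcyclohex-2-en-1-yl 2,2-dimethylpropanoate | CC(C)(C)C(=O)O[C@H]1C[C@@H](OC(C)=O)C(C)(C)C=C1[C@@H](O[Si](C)(C)C(C)(C)C)CCl | intermediate
13 | (1S,5R)-2-[(1R)-1-{[tert-butyl(dimethyl)silyl]oxy}-2-chloroethyl]-5-hydroxy-4,4-dimethylcyclohex-2-en-1-yl 2,2-dimethylpropanoate | CC(C)(C)C(=O)O[C@H]1C[C@@H](O)C(C)(C)C=C1[C@@H](O[Si](C)(C)C(C)(C)C)CCl | intermediate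
14 | (1S,5S)-5-bromo-2-[(1R)-1-{[tert-butyl(dimethyl)silyl]oxy}-2-chloroethyl]-4,4-dimethylcyclohex-2-en-1-yl 2,2-dimethylpropanoate | CC(C)(C)C(=O)O[C@H]1C[C@H](Br)C(C)(C)C=C1[C@@H](O[Si](C)(C)C(C)(C)C)CCl | intermediate
15 | (1S,5S)-5-bromo-2-[(1R)-1-{[tert-butyl(dimethyl)silyl]oxy}-2-chloroethyl]-4,4-dimethylcyclohex-2-en-1-ol | O[C@H]1C[C@H](Br)C(C)(C)C=C1[C@@H](O[Si](C)(C)C(C)(C)C)CCl | intermediate
16 | (1R,5S)-5-bromo-2-[(1R)-1-{[tert-butyl(dimethyl)silyl]oxy}-2-chloroethyl]-4,4-dimethylcyclohex-2-en-1-yl acetate | CC(=O)O[C@@H]1C[C@H](Br)C(C)(C)C=C1[C@@H](O[Si](C)(C)C(C)(C)C)CCl | intermediate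
17 | (1R,5S)-5-bromo-2-[(1S)-1-bromo-2-chloroethyl]-4,4-dimethylcyclohex-2-en-1-yl acetate | CC(=O)O[C@@H]1C[C@H](Br)C(C)(C)C=C1[C@H](Br)CCl | target

**Step count**

Total steps: 11. Longest linear sequence: 11 (1 → 17).

**Steps most likely to fail, with fallbacks**

Step 5. The cycloaddition may stall because the inside methyl group strains the s-cis diene, or it may give poor face or orientation control. The fallback replaces the catalyst by a covalently bound auxiliary. It sets out from 9: cycloaddition with (4S)-3-acryloyl-4-benzyl-1,3-oxazolidin-2-one and Et2AlCl (CH2Cl2, −100 → −78 °C) should give the imide adduct F1, since the chelated acrylimide is more reactive and its benzyl group screens one face (the auxiliary enantiomer being the one the chelate model assigns to the required face). Me(MeO)NH·HCl with AlMe3 should convert it into the N-methoxy-N-methylamide F2, and MeMgBr (THF, −78 → 0 °C) should give ketone 11, where the route is rejoined.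

Step 6. Epoxidation of the ring alkene may compete with oxygen insertion. The fallback brings the C5 oxygen in without a peracid. It sets out from 9: cycloaddition with nitroethylene (toluene, −20 → 25 °C) should give the nitro adduct F3. A Nef reaction with TiCl3 and NH4OAc (aq. THF) should give the C5 ketone F4, and NaBH4 with CeCl3·7H2O (MeOH, −78 °C) should add hydride to the face away from the pivalate to give the cis alcohol 13, where the route is rejoined. Face selectivity of this cycloaddition rests on the C1' centre alone, so diastereomers may have to be separated.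

Step 8. Elimination towards C6 or a 1,2-methyl shift from C4 may win over substitution at the neopentylic carbon. The fallback makes the C–Br bond from a C–B bond. It sets out from 9: thermal cycloaddition with 4,4,5,5-tetramethyl-2-vinyl-1,3,2-dioxaborolane (toluene, 100 °C) should give the pinacol boronate F5 with boron cis to the pivalate; regio- and face isomers would have to be removed. Addition of 3,5-bis(trifluoromethyl)phenyllithium (THF, −78 °C) and then N-bromosuccinimide should brominate the boronate complex with inversion and give 14, where the route is rejoined.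

**Further compounds**

F1 | step 5 | (1S,5R)-5-{[(4S)-4-benzyl-2-oxo-1,3-oxazolidin-3-yl]carbonyl}-2-[(1R)-1-{[tert-butyl(dimethyl)silyl]oxy}-2-chloroethyl]-4,4-dimethylcyclohex-2-en-1-yl 2,2-dimethylpropanoate | CC(C)(C)C(=O)O[C@H]1C[C@@H](C(=O)N2[C@@H](Cc3ccccc3)COC2=O)C(C)(C)C=C1[C@@H](O[Si](C)(C)C(C)(C)C)CCl
F2 | step 5 | (1S,5R)-2-[(1R)-1-{[tert-butyl(dimethyl)silyl]oxy}-2-chloroethyl]-5-[methoxy(methyl)carbamoyl]-4,4-dimethylcyclohex-2-en-1-yl 2,2-dimethylpropanoate | CC(C)(C)C(=O)O[C@H]1C[C@@H](C(=O)N(C)OC)C(C)(C)C=C1[C@@H](O[Si](C)(C)C(C)(C)C)CCl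
F3 | step 6 | (1S,5R)-2-[(1R)-1-{[tert-butyl(dimethyl)silyl]oxy}-2-chloroethyl]-4,4-dimethyl-5-nitrocyclohex-2-en-1-yl 2,2-dimethylpropanoate | CC(C)(C)C(=O)O[C@H]1C[C@@H]([N+](=O)[O-])C(C)(C)C=C1[C@@H](O[Si](C)(C)C(C)(C)C)CCl
F4 | step 6 | (1S)-2-[(1R)-1-{[tert-butyl(dimethyl)silyl]oxy}-2-chloroethyl]-4,4-dimethyl-5-oxocyclohex-2-en-1-yl 2,2-dimethylpropanoate | CC(C)(C)C(=O)O[C@H]1CC(=O)C(C)(C)C=C1[C@@H](O[Si](C)(C)C(C)(C)C)CCl
F5 | step 8 | (1S,5R)-2-[(1R)-1-{[tert-butyl(dimethyl)silyl]oxy}-2-chloroethyl]-4,4-dimethyl-5-(4,4,5,5-tetramethyl-1,3,2-dioxaborolan-2-yl)cyclohex-2-en-1-yl 2,2-dimethylpropanoate | CC(C)(C)C(=O)O[C@H]1C[C@@H](B2OC(C)(C)C(C)(C)O2)C(C)(C)C=C1[C@@H](O[Si](C)(C)C(C)(C)C)CCl
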